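**Plan**
1. Retrosynthetic cuts: C10=C11 is traced back to an 11-oxygenated ketone and then to the aldol bond C10–C11. Next come C7–C8 and C12–C13. The C15 acetate goes on last.
2. Enabling feature: in the cyclopentenone ring (C8–C12) the C9 carbonyl and the enone β-carbon C11 stand 1,3, so the ring is a dehydrated aldol. One oxygen placed between C10 and C11 turns it into a 2-benzyloxyoxan-5-one. That oxygen is both the α-leaving group of the C9 ketone and the acetal oxygen of a masked C11 aldehyde, so a two-electron reduction opens the ring, unmasks the aldehyde and recloses.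
3. This oxane is a pentopyranosid-4-ulose: sugar carbons C1–C5 of D-xylal become C11, C12, C8, C9 and C10.
4. Forward order: D-xylal diacetate gives the (R)-6-benzyloxypyran-3-one (oxane ring first). In one flask an alkenylzincate joins C12–C13 and an allylic iodide joins C7–C8. SmI2 then contracts the oxane to the cyclopentanone (PGE2 level), followed by desilylation and acetylation with loss of the 11-oxygen.
5. Stereochemistry is relayed from sugar C4 to the acetal carbon (Ferrier, 1,4-trans), then to C12 (anti addition), then to C8 (trans alkylation). Both relay centres end as sp2 carbons (C9, C11). C15 comes from (S)-oct-1-yn-3-ol, 13E from syn-hydrozirconation and 5Z from Z-selective cross-metathesis.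

Key step: step 9

Assumption: 3,4-di-O-acetyl-D-xylal, (S)-oct-1-yn-3-ol, methyl hex-5-enoate, (Z)-but-2-ene-1,4-diol, SmI2 in THF and the ruthenium dithiolate catalyst are taken as purchasable. Atoms carry prostaglandin numbers (C1 = ester carbon, ring = C8–C12, C15 = acetoxy carbon).

**Step 1**
Reactants: 1 3,4-di-O-acetyl-D-xylal
Product: 2 benzyl 4-O-acetyl-2,3-dideoxy-β-D-glycero-pent-2-enopyranoside [(3S,6R)-6-(benzyloxy)-3,6-dihydro-2H-pyran-3-yl acetate; 1,4-trans]
Conditions: BnOH, BF3·OEt2 (cat.), CH2Cl2, −20 → 0 °C; chromatographic removal of the 1,4-cis anomer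
Reagents that add atoms: benzyl alcohol OCc1ccccc1
Why: Ferrier rearrangement, in which BF3 ionises the allylic C3 acetate to the allyloxocarbenium ion and benzyl alcohol should add at sugar C1 mainly trans to the C4 acetate (both groups quasi-axial, anomeric and allylic effects), so that the D-configured C4 sets the new acetal centre as R and the diastereomeric anomer can still be removed at this stage.

**Step 2**
Reactants: 2 benzyl 4-O-acetyl-2,3-dideoxy-β-D-glycero-pent-2-enopyranoside
Product: 3 benzyl 2,3-dideoxy-β-D-glycero-pent-2-enopyranoside [(3S,6R)-6-(benzyloxy)-3,6-dihydro-2H-pyran-3-ol]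
Conditions: K2CO3 (cat.), MeOH, 0 °C
Reagents that add atoms: none
Why: Base-catalysed transesterification (Zemplén-type deacetylation) frees the allylic alcohol and touches neither the acetal nor a stereocentre.

**Step 3**
Reactants: 3 benzyl 2,3-dideoxy-β-D-glycero-pent-2-enopyranoside
Product: 4 (R)-6-(benzyloxy)-2H-pyran-3(6H)-one
Conditions: activated MnO2, CH2Cl2, rt
Reagents that add atoms: none
Why: Neutral MnO2 oxidation of an allylic alcohol gives the enone without acid that could anomerise the acetal carbon, which is now the only stereocentre and carries all the chirality taken from the sugar.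

**Step 4**
Reactants: 5 (S)-oct-1-yn-3-ol
Product: 6 (S)-tert-butyldimethyl(oct-1-yn-3-yloxy)silane
Conditions: TBSCl, imidazole, DMF, rt
Reagents that add atoms: tert-butyldimethylsilyl chloride CC(C)(C)[Si](C)(C)Cl
Why: Standard silylation of a secondary alcohol masks the C15 oxygen against the organometallic steps and leaves the S centre untouched.

**Step 5**
Reactants: 6 (S)-tert-butyldimethyl(oct-1-yn-3-yloxy)silane
Product: 8 (S,E)-tert-butyl[(1-iodooct-1-en-3-yl)oxy]dimethylsilane, via alkenylzirconocene chloride 7 (not isolated)
Conditions: Cp2Zr(H)Cl, THF, rt; then I2, 0 °C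
Reagents that add atoms: iodine II
Why: Hydrozirconation adds Zr–H syn and terminally to the alkyne and iodinolysis of the C–Zr bond goes with retention, which fixes the 13E geometry.

**Step 6**
Reactants: 9 methyl hex-5-enoate; 10 (Z)-but-2-ene-1,4-diol
Product: 11 methyl (Z)-7-hydroxyhept-5-enoate
Conditions: Ru(NHC)(3,6-dichlorobenzene-1,2-dithiolate) isopropoxybenzylidene catalyst (cat.), THF, 22 °C, slight vacuum
Reagents that add atoms: none
Why: Z-selective (stereoretentive) cross-metathesis, in which the dithiolate ligand forces an all-syn metallacyclobutane so that the Z geometry of 10 is handed on to the new C5=C6 bond while ester and free hydroxyl groups are tolerated.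

**Step 7**
Reactants: 11 methyl (Z)-7-hydroxyhept-5-enoate
Product: 12 methyl (Z)-7-iodohept-5-enoate
Conditions: I2, PPh3, imidazole, CH2Cl2, 0 °C, dark; used at once
Reagents that add atoms: iodine II
Why: Appel-type iodination proceeds by SN2 displacement of the oxyphosphonium group at the primary allylic carbon, which keeps the Z olefin when run cold and in the dark.

**Step 8**
Reactants: 8 (S,E)-tert-butyl[(1-iodooct-1-en-3-yl)oxy]dimethylsilane; 4 (R)-6-(benzyloxy)-2H-pyran-3(6H)-one; 12 methyl (Z)-7-iodohept-5-enoate
Product: 16 methyl (Z)-7-{(2R,3R,4R)-2-(benzyloxy)-3-[(1E,3S)-3-(tert-butyldimethylsilyloxy)oct-1-enyl]-5-oxooxan-4-yl}hept-5-enoate, via alkenyllithium 13 (not isolated), via lithium alkenyldimethylzincate 14 (not isolated), via zinc enolate 15 (not isolated)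
Conditions: 8, t-BuLi (2 equiv), Et2O, −78 °C; Me2Zn, THF, 0 °C; 4, −78 °C; then HMPA, 12, −78 → −40 °C; aqueous work-up
Reagents that add atoms: none
Why: Three-component coupling (tandem conjugate addition–enolate alkylation), in which the mixed zincate transfers only its alkenyl group to the enone β-carbon anti to the quasi-axial benzyloxy group (sets C12) and the regiodefined zinc enolate is alkylated by the allylic iodide anti to the new alkenyl group (sets C8 trans, which is also the thermodynamic arrangement).

**Step 9**
Reactants: 16 methyl (Z)-7-{(2R,3R,4R)-2-(benzyloxy)-3-[(1E,3S)-3-(tert-butyldimethylsilyloxy)oct-1-enyl]-5-oxooxan-4-yl}hept-5-enoate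
Product: 19 15-O-TBS-PGE2 methyl ester [methyl (5Z,11α,13E,15S)-15-(tert-butyldimethylsilyloxy)-11-hydroxy-9-oxoprosta-5,13-dien-1-oate], via samarium enolate hemiacetal alkoxide 17 (not isolated), via samarium enolate aldehyde 18 (not isolated)
Conditions: SmI2 (2.2 equiv, 0.1 M in THF, slow addition), THF, no proton source, −78 → −20 °C; pH 7 buffer
Reagents that add atoms: none
Why: Proposed new method: SmI2 transfers two electrons to the C9 ketone of 16, the ketyl expels the α-oxygen (the ring oxygen on C10, a good leaving group because it departs as a hemiacetal alkoxide) and the C9–C10 samarium(III) enolate 17 results regiospecifically; its hemiacetal alkoxide sheds benzyloxide, which bares the C11 aldehyde in 18, and enolate carbon C10 adds to C11, so that the oxane contracts to the cyclopentanone and the former ring oxygen ends up outside the ring as the 11-hydroxyl group. The closest known reaction types are the SmI2 cleavage of α-heterosubstituted ketones (cyclic α-alkoxy ketones included) to samarium enolates, SmI2-driven Reformatsky- and aldol-type cyclisations, and the SmI2 ring contraction of 6-deoxy-6-iodopyranosides, in which a reductive ring opening likewise frees the anomeric aldehyde for carbocyclisation; what has not been shown is their combination on an oxan-3-one acetal. The ring closes in the 5-(enolendo)-exo-trig mode, which is geometrically strained yet is the mode of every 1,4-dicarbonyl-to-cyclopentenone aldolisation, and it has no competitor because any other enolate/carbonyl pairing would give a three-membered ring. C8 and C12 are only carried through (no external base, low temperature), and the one new stereocentre, C11, should form with the bulky samarium alkoxide trans to the C12 alkenyl group (the all-trans PGE2 pattern, also favoured if the aldol is reversible), although its configuration is of no consequence because step 11 erases it. The step needs chemoselective reduction and regioselective enolate formation: only the ketone carries an α-leaving group, the ester, silyl ether, benzyl acetal and isolated olefins are inert to SmI2 without proton source or palladium, the site of the C–O bond dictates the C10 rather than the C8 enolate, and slow addition of just two equivalents keeps the reductant away from the short-lived aldehyde.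

**Step 10**
Reactants: 19 15-O-TBS-PGE2 methyl ester
Product: 20 PGE2 methyl ester [methyl (5Z,11α,13E,15S)-11,15-dihydroxy-9-oxoprosta-5,13-dien-1-oate]
Conditions: HF·pyridine, MeCN, 0 °C
Reagents that add atoms: none
Why: Fluoride-mediated cleavage of the allylic TBS ether under weakly acidic conditions spares the β-hydroxy ketone from retro-aldol and base-induced isomerisation and changes no stereocentre.

**Step 11**
Reactants: 20 PGE2 methyl ester
Product: 22 15-O-acetyl-PGA2 methyl ester [methyl (5Z,8R,12S,13E,15S)-15-acetoxy-9-oxoprosta-5,10,13-trien-1-oate], via 11,15-diacetate 21 (not isolated)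
Conditions: Ac2O, Et3N, DMAP (cat.), CH2Cl2, 0 °C → rt
Reagents that add atoms: acetic anhydride CC(=O)OC(C)=O
Why: Acetylation of both hydroxyl groups followed by amine-induced E1cB loss of the β-acetoxy group at C11 turns the C10–C11 bond into the enone olefin and leaves the C15 acetate, so that C11 is erased whichever epimer was carried and C8/C12 stay in their favoured trans relation under the mild base.

**Compound list**
1 | 3,4-di-O-acetyl-D-xylal | CC(=O)O[C@@H]1C=COC[C@H]1OC(C)=O | starting material
2 | benzyl 4-O-acetyl-2,3-dideoxy-β-D-glycero-pent-2-enopyranoside | CC(=O)O[C@@H]1CO[C@@H](OCc2ccccc2)C=C1 | intermediate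
3 | benzyl 2,3-dideoxy-β-D-glycero-pent-2-enopyranoside | O[C@@H]1CO[C@@H](OCc2ccccc2)C=C1 | intermediate
4 | (R)-6-(benzyloxy)-2H-pyran-3(6H)-one | O=C1CO[C@@H](OCc2ccccc2)C=C1 | intermediate
5 | (S)-oct-1-yn-3-ol | CCCCC[C@@H](C#C)O | starting material
6 | (S)-tert-butyldimethyl(oct-1-yn-3-yloxy)silane | CCCCC[C@@H](C#C)O[Si](C)(C)C(C)(C)C | intermediate
7 | (S,E)-alkenylzirconocene chloride (not isolated) | CCCCC[C@@H](/C=C/[Zr](Cl)(C1C=CC=C1)C1C=CC=C1)O[Si](C)(C)C(C)(C)C | intermediate
8 | (S,E)-tert-butyl[(1-iodooct-1-en-3-yl)oxy]dimethylsilane | CCCCC[C@@H](/C=C/I)O[Si](C)(C)C(C)(C)C | intermediate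
9 | methyl hex-5-enoate | C=CCCCC(=O)OC | starting material
10 | (Z)-but-2-ene-1,4-diol | OC/C=C\CO | starting material
11 | methyl (Z)-7-hydroxyhept-5-enoate | OC/C=C\CCCC(=O)OC | intermediate
12 | methyl (Z)-7-iodohept-5-enoate | IC/C=C\CCCC(=O)OC | intermediate
13 | (S,E)-alkenyllithium (not isolated) | CCCCC[C@@H](/C=C/[Li])O[Si](C)(C)C(C)(C)C | intermediate
14 | lithium alkenyldimethylzincate (not isolated) | [Li+].CCCCC[C@@H](/C=C/[Zn-](C)C)O[Si](C)(C)C(C)(C)C | intermediate
15 | zinc enolate of the conjugate adduct (not isolated) | [Li+].C[Zn-](C)OC1=C[C@@H](/C=C/[C@H](CCCCC)O[Si](C)(C)C(C)(C)C)[C@H](OCc2ccccc2)OC1 | intermediate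
16 | methyl (Z)-7-{(2R,3R,4R)-2-(benzyloxy)-3-[(1E,3S)-3-(tert-butyldimethylsilyloxy)oct-1-enyl]-5-oxooxan-4-yl}hept-5-enoate | O=C1CO[C@@H](OCc2ccccc2)[C@H](/C=C/[C@H](CCCCC)O[Si](C)(C)C(C)(C)C)[C@H]1C/C=C\CCCC(=O)OC | intermediate
17 | ring-opened samarium(III) enolate hemiacetal alkoxide (not isolated) | C=C(O[Sm](I)I)[C@H](C/C=C\CCCC(=O)OC)[C@H]([C@H](OCc1ccccc1)O[Sm](I)I)/C=C/[C@H](CCCCC)O[Si](C)(C)C(C)(C)C | intermediate
18 | samarium(III) enolate aldehyde (not isolated) | C=C(O[Sm](I)I)[C@H](C/C=C\CCCC(=O)OC)[C@H](C=O)/C=C/[C@H](CCCCC)O[Si](C)(C)C(C)(C)C | intermediate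
19 | 15-O-TBS-PGE2 methyl ester | CCCCC[C@@H](/C=C/[C@H]1[C@H](O)CC(=O)[C@@H]1C/C=C\CCCC(=O)OC)O[Si](C)(C)C(C)(C)C | intermediate
20 | PGE2 methyl ester | CCCCC[C@@H](/C=C/[C@H]1[C@H](O)CC(=O)[C@@H]1C/C=C\CCCC(=O)OC)O | intermediate
21 | PGE2 methyl ester 11,15-diacetate (not isolated) | CCCCC[C@@H](/C=C/[C@H]1[C@H](OC(C)=O)CC(=O)[C@@H]1C/C=C\CCCC(=O)OC)OC(C)=O | intermediate
22 | 15-O-acetyl-PGA2 methyl ester | CCCCC[C@@H](/C=C/[C@H]1C=CC(=O)[C@@H]1C/C=C\CCCC(=O)OC)OC(C)=O | target

Total step count: 11. Longest linear sequence: 7 (steps 1, 2, 3, 8, 9, 10, 11).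

**Steps most likely to fail**

1. Step 9 (Proposed new method).
   - Risk: proton transfer from the doubly activated C12–H of the unveiled aldehyde to the samarium enolate, or further reduction of the aldehyde, may outrun the strained 5-(enolendo) closure.
   - Fallback (known chemistry, from 16 back to 22): the two events are separated.
   - SmI2 in THF/MeOH at −78 °C is the protic α-deoxygenation of an α-alkoxy ketone. It quenches the enolate at once. After the hemiacetal loses benzyl alcohol on work-up, it should give the 10,11-seco keto aldehyde F1 (C9 methyl ketone, C11 aldehyde, C8/C12 as in 16).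
   - Piperidinium acetate in toluene then closes the same C10–C11 bond by an enamine aldol condensation. This should lead directly to 15-O-TBS-PGA2 methyl ester F2.
   - HF·pyridine gives PGA2 methyl ester F3, and Ac2O/pyridine returns to 22.

2. Step 8.
   - Risk: slow alkylation may let the zinc enolate exchange protons with the product (loss of regiocontrol, double alkylation), and the allylic iodide may drift from Z to E.
   - Fallback (from 4 and 8, through the same enolate 15, back to 16): the enolate is captured with the more reactive and geometrically inert propargylic electrophile methyl 7-iodohept-5-ynoate F4. This is made from purchasable methyl 7-hydroxyhept-5-ynoate with I2, PPh3 and imidazole.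
   - The capture should give the 5,6-didehydro adduct F5.
   - Lindlar semihydrogenation (H2, Pd/CaCO3–Pb, quinoline) then sets the 5Z olefin at a stage where no enone is present and returns to 16. Steps 6 and 7 fall away.

3. Step 1.
   - Risk: poor anomeric selectivity or incomplete separation of the anomers would erode the enantiomeric purity of 4, because the two anomers become enantiomers after step 3.
   - Fallback (it replaces 1 by purchasable furfuryl alcohol, so it sets out from no numbered compound, and it comes back at 4).
   - Achmatowicz rearrangement (NBS, aqueous THF, NaHCO3) should give 6-hydroxy-2H-pyran-3(6H)-one F6, whose lactol centre racemises freely.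
   - Dynamic kinetic acylation with isobutyric anhydride and a chiral isothiourea acyl-transfer catalyst should give (S)-6-(isobutyryloxy)-2H-pyran-3(6H)-one F7. The catalyst is benzotetramisole, both enantiomers are purchasable, and the one leading to the S ester is used.
   - Pd(0)-catalysed allylic substitution with benzyl alcohol (Pd2(dba)3, PPh3, CH2Cl2, 0 °C) proceeds with net retention by double inversion and returns to 4.

**Further compounds**
F1 | step 9 | 10,11-seco keto aldehyde (methyl (5Z,10E,12S)-8-acetyl-9-formyl-12-(tert-butyldimethylsilyloxy)heptadeca-5,10-dienoate, C8/C9 as drawn) | CC(=O)[C@H](C/C=C\CCCC(=O)OC)[C@H](C=O)/C=C/[C@H](CCCCC)O[Si](C)(C)C(C)(C)C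
F2 | step 9 | 15-O-TBS-PGA2 methyl ester | CCCCC[C@@H](/C=C/[C@H]1C=CC(=O)[C@@H]1C/C=C\CCCC(=O)OC)O[Si](C)(C)C(C)(C)C
F3 | step 9 | PGA2 methyl ester | CCCCC[C@@H](/C=C/[C@H]1C=CC(=O)[C@@H]1C/C=C\CCCC(=O)OC)O
F4 | step 8 | methyl 7-iodohept-5-ynoate | ICC#CCCCC(=O)OC
F5 | step 8 | 5,6-didehydro adduct (alkyne analogue of 16) | O=C1CO[C@@H](OCc2ccccc2)[C@H](/C=C/[C@H](CCCCC)O[Si](C)(C)C(C)(C)C)[C@H]1CC#CCCCC(=O)OC
F6 | step 1 | 6-hydroxy-2H-pyran-3(6H)-one (racemising lactol) | O=C1COC(O)C=C1
F7 | step 1 | (S)-6-(isobutyryloxy)-2H-pyran-3(6H)-one | O=C1CO[C@@H](OC(=O)C(C)C)C=C1
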